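**Retrosynthetic overview**

1. Target 23 ← quinone 22 ← dimethyl ether 21. Ring C (Cq2–CH2–C(CH3)=CH–Cbn–Cq1) is cut at Cbn–CH= (oxidative benzylic C–H/vinylsilane closure of 20) and at Cq2–CH2 (angular alkylation of ketone 12 with the (Z)-allylic bromide 18).
2. 12 ← α-ketol 11 (reductive removal of the tertiary OH).
3. Feature carrying the strategy: ring B, the five-membered ring made of Cq1 (prenyl-bearing, C-9a), Cbn (C-9), two arene carbons and Cq2 (aryl-bearing, C-4a), is a benzyl unit laid across the C-3=C-2 enol double bond of a 3-prenyl-2-hydroxyquinone. Cq1–Cbn comes from C-benzylation and Cq2–aryl from Friedel–Crafts attack on the C-2 ketone, so 11 ⇒ 7 + 9.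
4. 7 ← 2-prenylresorcinol 6 (Teuber oxidation) ← resorcinol bis-MOM ether (ortho-lithiation, prenylation); 9 ← alcohol 8; 18 ← propargyl alcohol 13.
5. Ring order: A (preformed quinone), then B (key step), then C (last); the arene is bought.

Key step: step 6

Assumption: which antipode of the chiral ammonium salt delivers (R)-10 cannot be predicted with confidence; both antipodes are accessible and the matching one is to be chosen in a first screen.
Locants: tricyclic and tetracyclic compounds carry fluorene numbering (Cq1 = C-9a, Cq2 = C-4a, Cbn = C-9).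

**Step 1**
Reactants: 1 resorcinol
Product: 2 1,3-bis(methoxymethoxy)benzene
Conditions: MOMCl (2.5 equiv), K2CO3, acetone, 0 °C → reflux
Reagents that add atoms: chloromethyl methyl ether, COCCl
Why: Williamson-type O-alkylation of both phenols should install two MOM ethers that direct the metalation of step 2 and can later be removed without harming a prenyl group.

**Step 2**
Reactants: 2 1,3-bis(methoxymethoxy)benzene; 3 prenyl bromide
Product: 5 1,3-bis(methoxymethoxy)-2-(3-methylbut-2-en-1-yl)benzene, via aryllithium 4 (not isolated)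
Conditions: n-BuLi (1.1 equiv), THF, 0 °C; then CuI (10 mol %), 3, −78 °C → rt
Reagents that add atoms: none
Why: directed ortho-metalation should occur only at C-2, flanked by both OMOM groups, and copper-assisted SN2 allylation of the aryllithium should give the linear prenyl arene.

**Step 3**
Reactants: 5 1,3-bis(methoxymethoxy)-2-(3-methylbut-2-en-1-yl)benzene
Product: 6 2-(3-methylbut-2-en-1-yl)benzene-1,3-diol
Conditions: 2 M HCl (aq), MeOH, rt
Reagents that add atoms: none
Why: acid-catalysed acetal exchange with methanol should cleave both MOM ethers, and dilute acid at room temperature should leave the prenyl group uncyclised.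

**Step 4**
Reactants: 6 2-(3-methylbut-2-en-1-yl)benzene-1,3-diol
Product: 7 2-hydroxy-3-(3-methylbut-2-en-1-yl)cyclohexa-2,5-diene-1,4-dione
Conditions: (KSO3)2NO (2.5 equiv), KH2PO4 (aq), acetone, 0 °C → rt
Reagents that add atoms: potassium nitrosodisulfonate (Fremy's salt), [K+].[K+].[O]N(S(=O)(=O)[O-])S(=O)(=O)[O-]
Why: Teuber oxidation should oxygenate the position para to one OH (the two are equivalent by symmetry), giving the 2-hydroxy-1,4-quinone with the prenyl group between OH and C=O; the alkene is inert to the nitroxide.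

**Step 5**
Reactants: 8 (2,5-dimethoxyphenyl)methanol
Product: 9 2-(bromomethyl)-1,4-dimethoxybenzene
Conditions: PBr3 (0.4 equiv), Et2O, 0 °C; used fresh
Reagents that add atoms: phosphorus tribromide, BrP(Br)Br
Why: SN2 displacement of the phosphite ester by bromide should give the reactive benzylic bromide cleanly.

**Step 6**
Reactants: 7 2-hydroxy-3-(3-methylbut-2-en-1-yl)cyclohexa-2,5-diene-1,4-dione; 9 2-(bromomethyl)-1,4-dimethoxybenzene
Product: 11 (4aS,9aS)-4a-hydroxy-5,8-dimethoxy-9a-(3-methylbut-2-en-1-yl)-4a,9-dihydro-1H-fluorene-1,4(9aH)-dione (cis-fused ketol), via trione 10 (not isolated)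
Conditions: (i) C2-symmetric N-spiro binaphthyl quaternary ammonium bromide bearing 3,4,5-trifluorophenyl groups (5 mol %, matching antipode), K2CO3 (s), PhMe, −20 °C; (ii) filter under Ar, then BF3·OEt2 (1.5 equiv), CH2Cl2, −40 → 0 °C
Reagents that add atoms: none
Why: Proposed new method: the ammonium salt of the vinylogous acid 7 (anion spread over O-2, C-2, C-3, C-4, O-4) should be benzylated at C-3 by 9 inside a tight ion pair with the chiral cation, which shields one face of C-3 and so sets Cq1 in the non-enolisable trione 10; the closest known reaction types are asymmetric phase-transfer C-benzylation of cyclic 2-substituted 1,3-dicarbonyl enolates and the racemic C-alkylation of 3-substituted 2-hydroxy-1,4-quinones to 3,3-disubstituted triones. BF3 should then chelate the vicinal C-1/C-2 dicarbonyl, and the arene carbon ortho to the CH2 and ortho to an OMe should attack C-2 in a 5-exo-trig Friedel–Crafts hydroxyalkylation that closes ring B, the closest known type being the acid-mediated cyclisation of 2-benzyl-1,3-dicarbonyl compounds to indenols. Cq2 is set by the substrate: the arene hangs from Cq1 through Cbn and can reach only the C-2 face syn to that CH2, so the OH ends up cis to prenyl and the 5/6 fusion is cis. The step needs C- over O-alkylation (soft benzylic bromide, non-polar medium, tight ion pair) and attack at C-2 and not at C-4 (C-2 is the non-conjugated centre of a 1,2-dione and the more electrophilic, C-4 is an enone carbonyl). The prenyl alkene should not compete because it could form only a four-membered or an anti-Markovnikov five-membered ring, and the tertiary ketol cannot dehydrate because Cq2 has no β-hydrogen.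

**Step 7**
Reactants: 11 cis-fused ketol
Product: 12 (4aR,9aS)-5,8-dimethoxy-9a-(3-methylbut-2-en-1-yl)-4a,9-dihydro-1H-fluorene-1,4(9aH)-dione
Conditions: SmI2 (2.1 equiv), THF, −78 °C, no proton source; then aq. NH4Cl (degassed)
Reagents that add atoms: none
Why: SmI2 reduction of an α-hydroxy ketone should expel the benzylic tertiary hydroxyl after two-electron transfer to the C-4 carbonyl, leaving a samarium enolate that resists further reduction until it is protonated at work-up to the cis-fused ketone (the C-4a configuration is of no consequence, since the centre is re-enolised in step 11).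

**Step 8**
Reactants: 13 prop-2-yn-1-ol
Product: 15 (Z)-3-iodo-2-methylprop-2-en-1-ol, via alkenylmagnesium 14 (not isolated)
Conditions: MeMgBr (2.5 equiv), CuI (10 mol %), THF–Et2O, −10 °C → rt; then I2, −78 → 0 °C
Reagents that add atoms: methylmagnesium bromide, C[Mg]Br; iodine, II
Why: copper-catalysed anti-carbomagnesiation of the propargylic alkoxide should place methyl on C-2 and magnesium on C-3 cis to the CH2O group (alkoxide chelation), and iodinolysis with retention fixes the Z geometry.

**Step 9**
Reactants: 15 (Z)-3-iodo-2-methylprop-2-en-1-ol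
Product: 17 (Z)-2-methyl-3-(trimethylsilyl)prop-2-en-1-ol, via silyl ether 16 (not isolated)
Conditions: n-BuLi (1.0 equiv), THF, −78 °C, then TMSCl; then t-BuLi (2.1 equiv), −78 °C → rt; aq. NH4Cl
Reagents that add atoms: chlorotrimethylsilane, C[Si](C)(C)Cl
Why: iodine–lithium exchange on the O-silylated iodide should give a configurationally stable alkenyllithium cis to the CH2OSiMe3 group, and a retro-[1,4]-Brook shift then moves silicon from oxygen to carbon with the Z geometry kept.

**Step 10**
Reactants: 17 (Z)-2-methyl-3-(trimethylsilyl)prop-2-en-1-ol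
Product: 18 (Z)-(3-bromo-2-methylprop-1-en-1-yl)trimethylsilane
Conditions: CBr4, PPh3, CH2Cl2, 0 °C
Reagents that add atoms: carbon tetrabromide, BrC(Br)(Br)Br
Why: the Appel reaction should convert the primary allylic alcohol into the bromide under neutral conditions that neither protodesilylate nor isomerise the vinylsilane.

**Step 11**
Reactants: 12 (4aR,9aS)-5,8-dimethoxy-9a-(3-methylbut-2-en-1-yl)-4a,9-dihydro-1H-fluorene-1,4(9aH)-dione; 18 (Z)-(3-bromo-2-methylprop-1-en-1-yl)trimethylsilane
Product: 20 (4aR,9aS)-5,8-dimethoxy-4a-[(Z)-2-methyl-3-(trimethylsilyl)prop-2-en-1-yl]-9a-(3-methylbut-2-en-1-yl)-4a,9-dihydro-1H-fluorene-1,4(9aH)-dione, via lithium enolate 19 (not isolated)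
Conditions: LiHMDS (1.05 equiv), THF, −78 °C; then 18, −78 → 0 °C
Reagents that add atoms: none
Why: C-4a–H is the only acidic site (α-keto and benzylic), and SN2 C-allylation of its lithium enolate should place the arm cis to prenyl, because that is the only face that keeps the benzo-fused five-membered ring cis-fused (a trans-fused indane-type ring would be severely strained).

**Step 12**
Reactants: 20 (4aR,9aS)-vinylsilane
Product: 21 (4aR,9R,9aS)-5,8-dimethoxy-9a-(3-methylbut-2-en-1-yl)-4a,9-(2-methylprop-1-ene-1,3-diyl)-4a,9-dihydro-1H-fluorene-1,4(9aH)-dione (bridge CH2 on C-4a, bridge =CH on C-9)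
Conditions: DDQ (1.5 equiv), 2,6-dichloropyridine, LiClO4, 4 Å MS, ClCH2CH2Cl, 0 °C → rt
Reagents that add atoms: none
Why: Proposed new method: DDQ should remove hydride from the only benzylic C–H bonds left (Cbn, ortho to OMe), and the resulting o-methoxybenzylic cation, which has no β-hydrogen, should be attacked at the silicon-bearing carbon of the (Z)-vinylsilane (six-membered ring, tertiary β-silyl cation), loss of silicon fixing the alkene as C(CH3)=CH–Cbn; the bridge can form only on the face of ring B that carries the arm, which sets Cbn, and the closest known reaction types are DDQ-mediated oxidative C–H cyclisations of benzylic ethers onto tethered π-nucleophiles and vinylsilane-terminated cation–olefin cyclisations.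

**Step 13**
Reactants: 21 tetracyclic dimethyl ether
Product: 23 target hydroquinone CNP0166383.1 (4aR,9R,9aS), via quinone 22 (not isolated)
Conditions: CAN (2.5 equiv), MeCN–H2O, 0 °C; then Na2S2O4 (aq), EtOAc, rt
Reagents that add atoms: water, O
Why: oxidative demethylation of the 2,3-dialkyl-1,4-dimethoxyarene by cerium(IV) should give the p-quinone without touching the isolated alkenes, and dithionite should reduce this quinone much faster than the non-aromatisable enedione of ring A.

**Compound list**

1 | benzene-1,3-diol (resorcinol) | Oc1cccc(O)c1 | starting material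
2 | 1,3-bis(methoxymethoxy)benzene | COCOc1cccc(OCOC)c1 | intermediate
3 | 1-bromo-3-methylbut-2-ene (prenyl bromide) | CC(C)=CCBr | starting material
4 | [2,6-bis(methoxymethoxy)phenyl]lithium | [Li]c1c(OCOC)cccc1OCOC | intermediate
5 | 1,3-bis(methoxymethoxy)-2-(3-methylbut-2-en-1-yl)benzene | COCOc1cccc(OCOC)c1CC=C(C)C | intermediate
6 | 2-(3-methylbut-2-en-1-yl)benzene-1,3-diol | CC(C)=CCc1c(O)cccc1O | intermediate
7 | 2-hydroxy-3-(3-methylbut-2-en-1-yl)cyclohexa-2,5-diene-1,4-dione | CC(C)=CCC1=C(O)C(=O)C=CC1=O | intermediate
8 | (2,5-dimethoxyphenyl)methanol | COc1ccc(OC)c(CO)c1 | starting material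
9 | 2-(bromomethyl)-1,4-dimethoxybenzene | COc1ccc(OC)c(CBr)c1 | intermediate
10 | (R)-3-(2,5-dimethoxybenzyl)-3-(3-methylbut-2-en-1-yl)cyclohex-5-ene-1,2,4-trione | CC(C)=CC[C@@]1(Cc2cc(OC)ccc2OC)C(=O)C=CC(=O)C1=O | intermediate
11 | (4aS,9aS)-4a-hydroxy-5,8-dimethoxy-9a-(3-methylbut-2-en-1-yl)-4a,9-dihydro-1H-fluorene-1,4(9aH)-dione | CC(C)=CC[C@@]12C(=O)C=CC(=O)[C@]1(O)c1c(OC)ccc(OC)c1C2 | intermediate
12 | (4aR,9aS)-5,8-dimethoxy-9a-(3-methylbut-2-en-1-yl)-4a,9-dihydro-1H-fluorene-1,4(9aH)-dione | CC(C)=CC[C@@]12C(=O)C=CC(=O)[C@@H]1c1c(OC)ccc(OC)c1C2 | intermediate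
13 | prop-2-yn-1-ol | C#CCO | starting material
14 | (Z)-[3-(bromomagnesiooxy)-2-methylprop-1-en-1-yl]magnesium bromide | C/C(CO[Mg]Br)=C/[Mg]Br | intermediate
15 | (Z)-3-iodo-2-methylprop-2-en-1-ol | OC/C(C)=C\I | intermediate
16 | (Z)-[(3-iodo-2-methylprop-2-en-1-yl)oxy]trimethylsilane | C[Si](C)(C)OC/C(C)=C\I | intermediate
17 | (Z)-2-methyl-3-(trimethylsilyl)prop-2-en-1-ol | OC/C(C)=C\[Si](C)(C)C | intermediate
18 | (Z)-(3-bromo-2-methylprop-1-en-1-yl)trimethylsilane | BrC/C(C)=C\[Si](C)(C)C | intermediate
19 | lithium C-4 enolate of 12 (C-4a=C-4 double bond, 9aS) | CC(C)=CC[C@@]12C(=O)C=CC(O[Li])=C1c1c(OC)ccc(OC)c1C2 | intermediate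
20 | (4aR,9aS)-5,8-dimethoxy-4a-[(Z)-2-methyl-3-(trimethylsilyl)prop-2-en-1-yl]-9a-(3-methylbut-2-en-1-yl)-4a,9-dihydro-1H-fluorene-1,4(9aH)-dione | CC(C)=CC[C@@]12C(=O)C=CC(=O)[C@]1(C/C(C)=C\[Si](C)(C)C)c1c(OC)ccc(OC)c1C2 | intermediate
21 | (4aR,9R,9aS)-5,8-dimethoxy-9a-(3-methylbut-2-en-1-yl)-4a,9-(2-methylprop-1-ene-1,3-diyl)-4a,9-dihydro-1H-fluorene-1,4(9aH)-dione (di-O-methyl target) | CC(C)=CC[C@@]12C(=O)C=CC(=O)[C@@]13CC(C)=C[C@@H]2c1c(OC)ccc(OC)c13 | intermediate
22 | (4aS,9R,9aS)-9a-(3-methylbut-2-en-1-yl)-4a,9-(2-methylprop-1-ene-1,3-diyl)-4a,9-dihydro-1H-fluorene-1,4,5,8(9aH)-tetrone | CC(C)=CC[C@@]12C(=O)C=CC(=O)[C@@]13CC(C)=C[C@@H]2C1=C3C(=O)C=CC1=O | intermediate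
23 | CNP0166383.1: (4aR,9R,9aS)-5,8-dihydroxy-9a-(3-methylbut-2-en-1-yl)-4a,9-(2-methylprop-1-ene-1,3-diyl)-4a,9-dihydro-1H-fluorene-1,4(9aH)-dione | CC(C)=CC[C@@]12C(=O)C=CC(=O)[C@@]13CC(C)=C[C@@H]2c1c(O)ccc(O)c13 | target

**Step count**

Total: 13 steps. Longest linear sequence: 9 steps (1, 2, 3, 4, 6, 7, 11, 12, 13, from resorcinol).

**Steps most likely to fail**

Step 6 (Proposed new method). The ambident hydroxyquinone anion may be benzylated on oxygen faster than on carbon, the chiral cation may discriminate the two faces of C-3 poorly, and base may degrade the quinone or the trione before ring closure. Fallback, setting out from 7 and 9 and coming back at 11: the lithium salt of 7 is alkylated with 9 in DMSO, a counter-ion and solvent combination established for C-alkylation of 3-substituted 2-hydroxyquinones by allylic and benzylic bromides. This would give the trione as a racemate, that is 10 together with its mirror image, the (S)-trione F1. The same BF3·OEt2 closure would give 11 together with the enantiomeric (4aR,9aR)-ketol F2. The two ketols are separated by preparative chromatography on a polysaccharide-carbamate chiral stationary phase and 11 is carried on.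

Step 12 (Proposed new method). Hydride abstraction from Cbn may be slow because the cation sits β to a ketone, and the cation may be intercepted by reduced DDQ or the oxidant may attack the vinylsilane before the ring closes. Fallback, setting out from 20 and coming back at 23: the arene is oxidised first with CAN (MeCN–H2O, 0 °C), which would give the uncyclised benzoquinone F3. A catalytic acid (for example Sc(OTf)3 in CH2Cl2–HFIP, 0 °C) should then isomerise this alkyl-p-benzoquinone to its o-quinone methide, whose methide carbon is Cbn, and the (Z)-vinylsilane should capture it by ipso substitution. That closure is redox-neutral and would deliver the hydroquinone 23 directly, without 21 and 22. Both events are established chemistry: isomerisation of alkyl-1,4-benzoquinones to o-quinone methides with interception by tethered π-nucleophiles, and ipso substitution of vinylsilanes by benzylic cations.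

Step 11. Bond formation at C-4a must occur next to a quaternary carbon and on the prenyl-bearing face, so O-allylation or simple recovery of 12 may take over. Fallback, setting out from 12 and coming back at 21: the enolate is alkylated with propargyl bromide (LiHMDS, THF), the slimmest sp3 electrophile, to give the 4a-propargyl diketone F4. DDQ in AcOH should then give the C-9 benzylic acetate F5 as an epimer mixture. FeBr3 in CH2Cl2 at −40 °C should ionise it, the terminal alkyne carbon should attack Cbn in the 6-endo mode (the 5-exo mode would need a primary vinyl cation), and bromide should capture the cyclohexenyl cation to give the bridged vinyl bromide F6. The position of its double bond is fixed because it derives from the triple bond. Stille coupling (Me4Sn, Pd(PPh3)4, CuI, DMF, 60 °C) then installs the methyl group and gives 21.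

**Further compounds**

F1 | step 6 | (S)-3-(2,5-dimethoxybenzyl)-3-(3-methylbut-2-en-1-yl)cyclohex-5-ene-1,2,4-trione (enantiomer of 10) | CC(C)=CC[C@]1(Cc2cc(OC)ccc2OC)C(=O)C=CC(=O)C1=O
F2 | step 6 | (4aR,9aR)-4a-hydroxy-5,8-dimethoxy-9a-(3-methylbut-2-en-1-yl)-4a,9-dihydro-1H-fluorene-1,4(9aH)-dione (enantiomer of 11) | CC(C)=CC[C@]12C(=O)C=CC(=O)[C@@]1(O)c1c(OC)ccc(OC)c1C2
F3 | step 12 | (4aS,9aS)-4a-[(Z)-2-methyl-3-(trimethylsilyl)prop-2-en-1-yl]-9a-(3-methylbut-2-en-1-yl)-4a,9-dihydro-1H-fluorene-1,4,5,8(9aH)-tetrone | CC(C)=CC[C@@]12C(=O)C=CC(=O)[C@]1(C/C(C)=C\[Si](C)(C)C)C1=C(C2)C(=O)C=CC1=O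
F4 | step 11 | (4aR,9aS)-5,8-dimethoxy-9a-(3-methylbut-2-en-1-yl)-4a-(prop-2-yn-1-yl)-4a,9-dihydro-1H-fluorene-1,4(9aH)-dione | CC(C)=CC[C@@]12C(=O)C=CC(=O)[C@]1(CC#C)c1c(OC)ccc(OC)c1C2
F5 | step 11 | 9-acetoxy derivative of F4 (C-9 epimer mixture) | CC(C)=CC[C@@]12C(=O)C=CC(=O)[C@]1(CC#C)c1c(OC)ccc(OC)c1C2OC(C)=O
F6 | step 11 | analogue of 21 with Br in place of the ring-C methyl group (4a,9-(2-bromoprop-1-ene-1,3-diyl) bridge) | CC(C)=CC[C@@]12C(=O)C=CC(=O)[C@@]13CC(Br)=C[C@@H]2c1c(OC)ccc(OC)c13
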